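## Analysis of the target

Target 24 is methyl 2-[(1S,4S,6R,10R,12R)-1-methyl-7-methylidene-6-(3-methylbut-2-en-1-yl)-12-(prop-1-en-2-yl)bicyclo[8.2.0]dodecan-4-yl]prop-2-enoate. It is a cyclobutane (C1, C10, C11, C12) trans-fused along C1–C10 to a ten-membered carbocycle (C1 to C10); these atom numbers are used for all ring-expanded compounds below. Three contiguous stereocentres sit on the four-membered ring: quaternary C1 (CH3), C10 (H trans to that CH3) and C12 (prop-1-en-2-yl cis to the CH3). Two isolated ones sit on the far side of the medium ring: C4 (acrylate unit) and C6 (prenyl), 1,3-trans across C5. The only sp2 ring atom is C7 and there is no ring olefin, so a late hydrogenation of a ring C=C next to four other C=C bonds is not available. Sensitive groups are the 2-substituted acrylate (Michael acceptor, no hydrides or organometallics), three isolated olefins of different nucleophilicity, and the vinylcyclobutane (acid, heat). The feature the strategy uses: ring atoms C1–C6, with CH3 on C1 and a C3 unit on C4, carry the substitution pattern of carvone (C2 methyl, C5 prop-1-en-2-yl) once a transannular bond C1–C6 is imagined. In addition, the trans arrangement of C2 and C9 across C1–C10 is that of an (E)-C1=C10 olefin, so the cyclobutane reads as a suprafacial [2+2] adduct of an (E)-cyclodecene. The hard points are the ten-membered ring, the quaternary C1 in a strained trans-fused ring, and relaying the single chiral-pool centre (C4) to C1, C10, C12 and C6 through a mobile medium ring.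

## Retrosynthetic reasoning

24 to 23: the trisubstituted C=C of the prenyl group is cut by cross-metathesis. It comes last because it is the most nucleophilic and most oxidisable olefin; an allyl group is inert to the ketene, the oxidants and the acids used earlier.

23 to 19: the acrylate is traced back to a silyl-protected allylic alcohol. The ester would not survive hydride, organolithium or KH steps, and no late reaction can tell the two prop-1-en-2-yl groups apart. The C3 unit on C4 is therefore oxidised on carvone itself, where it is the only electron-rich olefin.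

19 to 18: the C7 methylidene comes from a C7 ketone. A ketone at C7 also makes C6 epimerisable, which gives a handle on that centre.

18 to 16: the C6–allyl bond is cut and the C7 ketone is written as an enol ether. This gives enol triflate 16 (C6–OTf, C7–OEt). Cross-coupling at C6 and hydrolysis move the carbonyl from C6 to C7 and form the C–C bond, a 1,2-carbonyl transposition with alkylation in one flask.

16 to 13: the cyclobutane bonds C10–C11 and C1–C12 are cut, with a carbonyl placed on C11. This gives the (E)-C10=C1 olefin of 13 and a ketene that already carries the prop-1-en-2-yl group. The cut is made here because a stereospecific suprafacial addition to an E trisubstituted olefin gives exactly the trans fusion with quaternary C1. The normal regiochemistry of ketene additions (carbonyl carbon to the less substituted C10) puts the substituted carbon at C12 next to C1.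

13 to 10 (key): the transannular bond C6–C1 is re-formed and C8–C9 is cut. The ten-membered ring collapses to the 1,2-dialkenylcyclohexanol 10. The forward [3,3] shift must give the E olefin and an enolate of defined position.

10 to 5: the carbinol comes from ketone 9 by 1,2-addition of a 1-alkoxyvinyl nucleophile. The vinyl group on the quaternary carbon comes from enone 5 by conjugate reduction, aldol addition and dehydration.

5 to 1: allylic chlorination of (S)-carvone 1, acetate displacement, methanolysis and silylation.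

## Alternatives that were turned down

Alternative 1: the textbook route closes the ten-membered ring last, at C2=C3, by ring-closing metathesis on a preformed cyclobutane. Diene A1 would give cyclodecene A2, which would then be hydrogenated. It was turned down for these reasons: ring-closing metathesis to a ten-membered ring fights strain and entropy, and one partner is a vinyl group on quaternary C1. The ring olefin of A2 would have to be reduced next to four other C=C bonds, so all of them would need masks. C4 and C6 would be set on an open chain without ring control, and the trans-fused cyclobutane would still need its own enantioselective synthesis. The count goes well above twenty steps.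

Alternative 2: Grob fragmentation of a cyclobutane-annulated decalin across the C7–C2 bond. Hydroxy mesylate A3 would give cyclodecenone A4 (C7 ketone, C2=C3 olefin). It was turned down because an enone–olefin photoadduct places its carbonyl next to the ring fusion and not at C7, so the tricycle needs a long relocation of functionality. Its trans four/six junction is the less stable, epimerisable one. A3 has more stereocentres than the target, and A4 again carries a ring olefin that must be reduced selectively.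

Alternative 3: anionic oxy-Cope rearrangement with a cyclobutenyl group, starting from the enantiomer of 1. Conjugate allylation would set C6 trans to C4 directly; vinylation and addition of a cyclobut-1-enyl organometallic would give carbinol A5. Rearrangement and enolate methylation would give A6 with the four-membered ring already fused. It was turned down because three corrections outweigh the gain. The oxygen ends on C2 as a neopentyl ring ketone that must be removed. The carvone methyl ends on C7 inside an endocyclic C7=C8 olefin that would have to be moved against thermodynamics. C12 has no handle for the prop-1-en-2-yl group unless a chiral, racemic cyclobutenyl reagent is used, which gives diastereomers.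

Key step: step 7

Step 1
Reactants: 1 (S)-(+)-carvone
Product: 2 (5S)-5-(3-chloroprop-1-en-2-yl)-2-methylcyclohex-2-en-1-one
Conditions: Ca(OCl)2, solid CO2, CH2Cl2/H2O, 0 °C to rt
Reagents that add atoms: calcium hypochlorite, [Ca+2].[O-]Cl.[O-]Cl
Why: Ene-type allylic chlorination by HOCl attacks only the electron-rich 1,1-disubstituted olefin; the enone C=C is inert and C5 is not touched.

Step 2
Reactants: 2 (5S)-5-(3-chloroprop-1-en-2-yl)-2-methylcyclohex-2-en-1-one
Product: 4 (5S)-5-(3-hydroxyprop-1-en-2-yl)-2-methylcyclohex-2-en-1-one, via acetate 3 (not isolated)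
Conditions: KOAc, DMF, 60 °C; then K2CO3 (cat.), MeOH, 0 °C
Reagents that add atoms: potassium acetate, CC(=O)[O-].[K+]
Why: SN2 displacement of the primary allylic chloride by acetate and methanolysis of the ester should give the allylic alcohol without touching the enone.

Step 3
Reactants: 4 (5S)-5-(3-hydroxyprop-1-en-2-yl)-2-methylcyclohex-2-en-1-one
Product: 5 (5S)-5-{3-[(tert-butyldiphenylsilyl)oxy]prop-1-en-2-yl}-2-methylcyclohex-2-en-1-one
Conditions: TBDPSCl, imidazole, CH2Cl2, rt
Reagents that add atoms: tert-butyl(chloro)diphenylsilane, CC(C)(C)[Si](Cl)(c1ccccc1)c1ccccc1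
Why: Silylation of the primary alcohol; the bulky silyl ether should survive hydride, organolithium, KH, amine and mild acid conditions and masks the future acrylate.

Step 4
Reactants: 5 (5S)-5-{3-[(tert-butyldiphenylsilyl)oxy]prop-1-en-2-yl}-2-methylcyclohex-2-en-1-one
Product: 7 (2S,5S)-2-(1-hydroxyethyl)-2-methyl-5-{3-[(tert-butyldiphenylsilyl)oxy]prop-1-en-2-yl}cyclohexan-1-one (carbinol epimers), via lithium enolate 6 (not isolated)
Conditions: LiBH(s-Bu)3, THF, −78 °C; CH3CHO, −78 °C; AcOH
Reagents that add atoms: acetaldehyde, CC=O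
Why: Conjugate hydride reduction gives the C1–C2 enolate regiospecifically and its aldol addition creates the quaternary carbon (reductive aldol reaction). The aldehyde should enter axially, cis to the C5 side chain; both new centres are erased later, so their configuration is not critical.

Step 5
Reactants: 7 (2S,5S)-2-(1-hydroxyethyl)-2-methyl-5-{3-[(tert-butyldiphenylsilyl)oxy]prop-1-en-2-yl}cyclohexan-1-one
Product: 9 (2S,5S)-2-ethenyl-2-methyl-5-{3-[(tert-butyldiphenylsilyl)oxy]prop-1-en-2-yl}cyclohexan-1-one, via mesylate 8 (not isolated)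
Conditions: MsCl, Et3N, CH2Cl2, 0 °C; then DBU, toluene, 80 °C
Reagents that add atoms: none
Why: E2 elimination of the mesylate can only use the methyl hydrogens, so the vinyl group forms. The quaternary α-carbon excludes E1cB pathways and the mesylate cannot undergo retro-aldol cleavage.

Step 6
Reactants: 9 (2S,5S)-2-ethenyl-2-methyl-5-{3-[(tert-butyldiphenylsilyl)oxy]prop-1-en-2-yl}cyclohexan-1-one
Product: 10 (1S,2S,5S)-1-(1-ethoxyethenyl)-2-ethenyl-2-methyl-5-{3-[(tert-butyldiphenylsilyl)oxy]prop-1-en-2-yl}cyclohexan-1-ol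
Conditions: ethyl vinyl ether, t-BuLi, THF, −78 to 0 °C; then 9, −78 °C; H2O
Reagents that add atoms: ethyl vinyl ether, C=COCC
Why: 1,2-Addition of 1-ethoxyvinyllithium to the ketone, expected axially and anti to the axial C2 vinyl group, gives the trans-dialkenyl carbinol. The carbinol centre is destroyed in step 7, and its epimer would lead to the same E ring olefin.

Step 7
Reactants: 10 (1S,2S,5S)-1-(1-ethoxyethenyl)-2-ethenyl-2-methyl-5-{3-[(tert-butyldiphenylsilyl)oxy]prop-1-en-2-yl}cyclohexan-1-ol
Product: 13 (1E,5E,9S)-2-ethoxy-6-methyl-9-{3-[(tert-butyldiphenylsilyl)oxy]prop-1-en-2-yl}cyclodeca-1,5-dien-1-yl trifluoromethanesulfonate, via potassium alkoxide 11 (not isolated), via potassium enolate 12 (not isolated)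
Conditions: KH, 18-crown-6, THF, 0 to 40 °C; then PhNTf2, −78 to 0 °C
Reagents that add atoms: N-phenylbis(trifluoromethanesulfonimide), O=S(=O)(N(c1ccccc1)S(=O)(=O)C(F)(F)F)C(F)(F)F
Why: Deprotonation gives alkoxide 11, whose [3,3]-sigmatropic shift (anionic oxy-Cope rearrangement) forms the C8–C9 bond between the two terminal CH2 carbons and cleaves the C6–C1 bond, the former C1–C2 bond of carvone. The ten-membered ring therefore arises by four-carbon ring expansion of the cyclohexane and not by an end-to-end cyclisation, so no exo or endo closure mode and no high-dilution entropy problem are involved. The closest known reaction type is the anionic oxy-Cope ring expansion of trans-1,2-dialkenylcyclohexanols to (E)-cyclodec-5-enone enolates with trapping of the enolate in the same flask. The shift should pass through a chair transition state with both alkenyl groups equatorial, in which the C1–C2 ring bond is pseudo-equatorial; this fixes the E geometry of the new C10=C1 olefin, the one selectivity that later steps need, and a chair from the epimeric carbinol would give the same E olefin. No sp3 stereocentre is formed: the quaternary carbon is turned into the E olefin that later dictates the trans ring fusion, and C4 is untouched. Enolate 12 forms irreversibly with oxygen on C6 and the ethoxy group on C7, and the triflating agent reacts at oxygen, so the C6–O bond is stored as a leaving group and C7 as a masked ketone. The alkoxide acceleration should allow 40 °C or below, which matters because the (1E,5E)-diene 13 can undergo neutral Cope reversal on heating and is kept cold until step 8 has consumed the C10=C1 olefin.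

Step 8
Reactants: 13 (1E,5E,9S)-2-ethoxy-6-methyl-9-{3-[(tert-butyldiphenylsilyl)oxy]prop-1-en-2-yl}cyclodeca-1,5-dien-1-yl trifluoromethanesulfonate
Product: 14 (1S,4S,6E,10S,12R)-7-ethoxy-1-methyl-11-oxo-12-(prop-1-en-2-yl)-4-{3-[(tert-butyldiphenylsilyl)oxy]prop-1-en-2-yl}bicyclo[8.2.0]dodec-6-en-6-yl trifluoromethanesulfonate (spatial arrangement at C1, C4, C10 and C12 as in 24)
Conditions: 3-methylbut-2-enoyl chloride (slow addition), Et3N, CH2Cl2, 40 °C
Reagents that add atoms: 3-methylbut-2-enoyl chloride, CC(C)=CC(Cl)=O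
Why: 1,4-Dehydrochlorination gives the vinylketene, whose thermal ketene–olefin [2+2] cycloaddition is suprafacial on the strained (E)-C10=C1 olefin, so the E geometry becomes the trans ring fusion; the carbonyl carbon bonds to the less substituted C10 and the substituted carbon to C1. The ketene should approach the outer face of the crossed germacrane-type conformer in which the C1 methyl and the C4 side chain lie on the same side, which sets C1 and C10 relative to C4, and the larger ketene substituent should turn to the more hindered face, cis to the CH3, which sets C12. The tetrasubstituted push-pull enol triflate olefin and the side-chain olefin with its allylic oxygen are unstrained and less nucleophilic.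

Step 9
Reactants: 14 (1S,4S,6E,10S,12R)-7-ethoxy-1-methyl-11-oxo-12-(prop-1-en-2-yl)-4-{3-[(tert-butyldiphenylsilyl)oxy]prop-1-en-2-yl}bicyclo[8.2.0]dodec-6-en-6-yl trifluoromethanesulfonate
Product: 16 (1S,4S,6E,10R,12R)-7-ethoxy-1-methyl-12-(prop-1-en-2-yl)-4-{3-[(tert-butyldiphenylsilyl)oxy]prop-1-en-2-yl}bicyclo[8.2.0]dodec-6-en-6-yl trifluoromethanesulfonate, via tosylhydrazone 15 (not isolated)
Conditions: TsNHNH2, EtOH/THF, rt; then catecholborane, CHCl3, 0 °C; NaOAc·3H2O, 60 °C
Reagents that add atoms: none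
Why: The strained cyclobutanone is the only ketone present and should condense readily; reduction of the tosylhydrazone with catecholborane, then loss of sulfinate and dinitrogen, gives the CH2 group under near-neutral conditions. This removes the carbonyl before base can epimerise C10 or C12 or conjugate the prop-1-en-2-yl group.

Step 10
Reactants: 16 (1S,4S,6E,10R,12R)-7-ethoxy-1-methyl-12-(prop-1-en-2-yl)-4-{3-[(tert-butyldiphenylsilyl)oxy]prop-1-en-2-yl}bicyclo[8.2.0]dodec-6-en-6-yl trifluoromethanesulfonate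
Product: 18 (1S,4S,6R,10R,12R)-1-methyl-6-(prop-2-en-1-yl)-12-(prop-1-en-2-yl)-4-{3-[(tert-butyldiphenylsilyl)oxy]prop-1-en-2-yl}bicyclo[8.2.0]dodecan-7-one, via enol ether 17 (not isolated)
Conditions: allylSnBu3, Pd2(dba)3 (cat.), AsPh3, LiCl, NMP, 50 °C; then 1 M HCl, THF, 0 °C
Reagents that add atoms: allyltributylstannane, C=CC[Sn](CCCC)(CCCC)CCCC; water, O
Why: Stille coupling of the enol triflate forms the C6–allyl bond with retention of olefin geometry, and hydrolysis of the enol ether unveils the C7 ketone, so the carbonyl moves from C6 to C7 (alkylative 1,2-carbonyl transposition). Protonation at C6 from the outer face of the Z enol ether in the crossed conformer should give the 6R epimer; C6 is then α to the ketone, so the epimers can be equilibrated with DBU and the minor one recycled.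

Step 11
Reactants: 18 (1S,4S,6R,10R,12R)-1-methyl-6-(prop-2-en-1-yl)-12-(prop-1-en-2-yl)-4-{3-[(tert-butyldiphenylsilyl)oxy]prop-1-en-2-yl}bicyclo[8.2.0]dodecan-7-one
Product: 19 tert-butyl({2-[(1S,4S,6R,10R,12R)-1-methyl-7-methylidene-6-(prop-2-en-1-yl)-12-(prop-1-en-2-yl)bicyclo[8.2.0]dodecan-4-yl]prop-2-en-1-yl}oxy)diphenylsilane
Conditions: Cp2TiMe2, toluene/THF, 65 °C, dark
Reagents that add atoms: dimethyltitanocene, C[Ti](C)(C1C=CC=C1)C1C=CC=C1
Why: Petasis methylenation converts the hindered, enolisable medium-ring ketone into the exocyclic methylene under non-basic conditions, so the C6 configuration set in step 10 is kept.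

Step 12
Reactants: 19 tert-butyl({2-[(1S,4S,6R,10R,12R)-1-methyl-7-methylidene-6-(prop-2-en-1-yl)-12-(prop-1-en-2-yl)bicyclo[8.2.0]dodecan-4-yl]prop-2-en-1-yl}oxy)diphenylsilane
Product: 20 2-[(1S,4S,6R,10R,12R)-1-methyl-7-methylidene-6-(prop-2-en-1-yl)-12-(prop-1-en-2-yl)bicyclo[8.2.0]dodecan-4-yl]prop-2-en-1-ol
Conditions: Bu4NF, THF, rt
Reagents that add atoms: none
Why: Fluoride cleavage of the silyl ether; no other group in 19 responds to fluoride.

Step 13
Reactants: 20 2-[(1S,4S,6R,10R,12R)-1-methyl-7-methylidene-6-(prop-2-en-1-yl)-12-(prop-1-en-2-yl)bicyclo[8.2.0]dodecan-4-yl]prop-2-en-1-ol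
Product: 22 2-[(1S,4S,6R,10R,12R)-1-methyl-7-methylidene-6-(prop-2-en-1-yl)-12-(prop-1-en-2-yl)bicyclo[8.2.0]dodecan-4-yl]prop-2-enoic acid, via enal 21 (not isolated)
Conditions: MnO2, CH2Cl2, rt, filtration; then NaClO2, NaH2PO4, 2-methylbut-2-ene, t-BuOH/H2O, 0 °C to rt
Reagents that add atoms: sodium chlorite, [Na+].[O-]Cl=O
Why: MnO2 oxidises only the allylic alcohol, and the Pinnick oxidation takes the enal to the acid while the scavenger removes HOCl. At this stage the molecule holds only mono- and 1,1-disubstituted olefins, which are little prone to chlorination.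

Step 14
Reactants: 22 2-[(1S,4S,6R,10R,12R)-1-methyl-7-methylidene-6-(prop-2-en-1-yl)-12-(prop-1-en-2-yl)bicyclo[8.2.0]dodecan-4-yl]prop-2-enoic acid
Product: 23 methyl 2-[(1S,4S,6R,10R,12R)-1-methyl-7-methylidene-6-(prop-2-en-1-yl)-12-(prop-1-en-2-yl)bicyclo[8.2.0]dodecan-4-yl]prop-2-enoate
Conditions: MeI, K2CO3, DMF, rt
Reagents that add atoms: iodomethane, CI
Why: O-Alkylation of the carboxylate gives the methyl ester under conditions too mild for conjugate addition to the acrylate.

Step 15
Reactants: 23 methyl 2-[(1S,4S,6R,10R,12R)-1-methyl-7-methylidene-6-(prop-2-en-1-yl)-12-(prop-1-en-2-yl)bicyclo[8.2.0]dodecan-4-yl]prop-2-enoate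
Product: 24 methyl 2-[(1S,4S,6R,10R,12R)-1-methyl-7-methylidene-6-(3-methylbut-2-en-1-yl)-12-(prop-1-en-2-yl)bicyclo[8.2.0]dodecan-4-yl]prop-2-enoate (target)
Conditions: second-generation Grubbs catalyst RuCl2(=CHPh)(PCy3)(H2IMes) (5 mol %), 2-methylbut-2-ene/CH2Cl2, 40 °C
Reagents that add atoms: 2-methylbut-2-ene, CC=C(C)C
Why: Olefin cross-metathesis with excess 2-methylbut-2-ene converts the monosubstituted allyl olefin into the prenyl group. The three 1,1-disubstituted olefins, including the electron-poor acrylate, should not engage the catalyst under these conditions, and no stereocentre is touched.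

Compound list

1 | (S)-(+)-carvone, (5S)-2-methyl-5-(prop-1-en-2-yl)cyclohex-2-en-1-one | CC1=CC[C@@H](CC1=O)C(=C)C | starting material
2 | (5S)-5-(3-chloroprop-1-en-2-yl)-2-methylcyclohex-2-en-1-one | CC1=CC[C@@H](CC1=O)C(=C)CCl | intermediate
3 | 2-[(1S)-4-methyl-5-oxocyclohex-3-en-1-yl]prop-2-en-1-yl acetate | CC1=CC[C@@H](CC1=O)C(=C)COC(C)=O | intermediate (not isolated)
4 | (5S)-5-(3-hydroxyprop-1-en-2-yl)-2-methylcyclohex-2-en-1-one | CC1=CC[C@@H](CC1=O)C(=C)CO | intermediate
5 | (5S)-5-{3-[(tert-butyldiphenylsilyl)oxy]prop-1-en-2-yl}-2-methylcyclohex-2-en-1-one | CC1=CC[C@@H](CC1=O)C(=C)CO[Si](c1ccccc1)(c1ccccc1)C(C)(C)C | intermediate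
6 | lithium (5S)-5-{3-[(tert-butyldiphenylsilyl)oxy]prop-1-en-2-yl}-2-methylcyclohex-1-en-1-olate | [Li+].[O-]C1=C(C)CC[C@@H](C1)C(=C)CO[Si](c1ccccc1)(c1ccccc1)C(C)(C)C | intermediate (not isolated)
7 | (2S,5S)-2-(1-hydroxyethyl)-2-methyl-5-{3-[(tert-butyldiphenylsilyl)oxy]prop-1-en-2-yl}cyclohexan-1-one, carbinol epimers | O=C1C[C@@H](C(=C)CO[Si](c2ccccc2)(c2ccccc2)C(C)(C)C)CC[C@@]1(C)C(C)O | intermediate
8 | methanesulfonate of 7 | O=C1C[C@@H](C(=C)CO[Si](c2ccccc2)(c2ccccc2)C(C)(C)C)CC[C@@]1(C)C(C)OS(C)(=O)=O | intermediate (not isolated)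
9 | (2S,5S)-2-ethenyl-2-methyl-5-{3-[(tert-butyldiphenylsilyl)oxy]prop-1-en-2-yl}cyclohexan-1-one | O=C1C[C@@H](C(=C)CO[Si](c2ccccc2)(c2ccccc2)C(C)(C)C)CC[C@@]1(C)C=C | intermediate
10 | (1S,2S,5S)-1-(1-ethoxyethenyl)-2-ethenyl-2-methyl-5-{3-[(tert-butyldiphenylsilyl)oxy]prop-1-en-2-yl}cyclohexan-1-ol | O[C@@]1(C(=C)OCC)C[C@@H](C(=C)CO[Si](c2ccccc2)(c2ccccc2)C(C)(C)C)CC[C@@]1(C)C=C | intermediate
11 | potassium alkoxide of 10 | [K+].[O-][C@@]1(C(=C)OCC)C[C@@H](C(=C)CO[Si](c2ccccc2)(c2ccccc2)C(C)(C)C)CC[C@@]1(C)C=C | intermediate (not isolated)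
12 | potassium (1E,5E,9S)-2-ethoxy-6-methyl-9-{3-[(tert-butyldiphenylsilyl)oxy]prop-1-en-2-yl}cyclodeca-1,5-dien-1-olate | [K+].CCO/C1=C(/[O-])C[C@@H](C(=C)CO[Si](c2ccccc2)(c2ccccc2)C(C)(C)C)CC/C(C)=C/CC1 | intermediate (not isolated)
13 | (1E,5E,9S)-2-ethoxy-6-methyl-9-{3-[(tert-butyldiphenylsilyl)oxy]prop-1-en-2-yl}cyclodeca-1,5-dien-1-yl trifluoromethanesulfonate | CCO/C1=C(/OS(=O)(=O)C(F)(F)F)C[C@@H](C(=C)CO[Si](c2ccccc2)(c2ccccc2)C(C)(C)C)CC/C(C)=C/CC1 | intermediate
14 | (1S,4S,6E,10S,12R)-7-ethoxy-1-methyl-11-oxo-12-(prop-1-en-2-yl)-4-{3-[(tert-butyldiphenylsilyl)oxy]prop-1-en-2-yl}bicyclo[8.2.0]dodec-6-en-6-yl trifluoromethanesulfonate | FC(F)(F)S(=O)(=O)O/C1=C(/OCC)CC[C@@H]2C(=O)[C@H](C(=C)C)[C@@]2(C)CC[C@H](C(=C)CO[Si](c3ccccc3)(c3ccccc3)C(C)(C)C)C1 | intermediate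
15 | C11 tosylhydrazone of 14 | FC(F)(F)S(=O)(=O)O/C1=C(/OCC)CC[C@@H]2C(=NNS(=O)(=O)c3ccc(C)cc3)[C@H](C(=C)C)[C@@]2(C)CC[C@H](C(=C)CO[Si](c3ccccc3)(c3ccccc3)C(C)(C)C)C1 | intermediate (not isolated)
16 | (1S,4S,6E,10R,12R)-7-ethoxy-1-methyl-12-(prop-1-en-2-yl)-4-{3-[(tert-butyldiphenylsilyl)oxy]prop-1-en-2-yl}bicyclo[8.2.0]dodec-6-en-6-yl trifluoromethanesulfonate | FC(F)(F)S(=O)(=O)O/C1=C(/OCC)CC[C@@H]2C[C@H](C(=C)C)[C@@]2(C)CC[C@H](C(=C)CO[Si](c3ccccc3)(c3ccccc3)C(C)(C)C)C1 | intermediate
17 | (1S,4S,6Z,10R,12R)-7-ethoxy-1-methyl-6-(prop-2-en-1-yl)-12-(prop-1-en-2-yl)-4-{3-[(tert-butyldiphenylsilyl)oxy]prop-1-en-2-yl}bicyclo[8.2.0]dodec-6-ene | C=CC/C1=C(/OCC)CC[C@@H]2C[C@H](C(=C)C)[C@@]2(C)CC[C@H](C(=C)CO[Si](c3ccccc3)(c3ccccc3)C(C)(C)C)C1 | intermediate (not isolated)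
18 | (1S,4S,6R,10R,12R)-1-methyl-6-(prop-2-en-1-yl)-12-(prop-1-en-2-yl)-4-{3-[(tert-butyldiphenylsilyl)oxy]prop-1-en-2-yl}bicyclo[8.2.0]dodecan-7-one | O=C1CC[C@@H]2C[C@H](C(=C)C)[C@@]2(C)CC[C@H](C(=C)CO[Si](c3ccccc3)(c3ccccc3)C(C)(C)C)C[C@H]1CC=C | intermediate
19 | tert-butyl({2-[(1S,4S,6R,10R,12R)-1-methyl-7-methylidene-6-(prop-2-en-1-yl)-12-(prop-1-en-2-yl)bicyclo[8.2.0]dodecan-4-yl]prop-2-en-1-yl}oxy)diphenylsilane | C=C1CC[C@@H]2C[C@H](C(=C)C)[C@@]2(C)CC[C@H](C(=C)CO[Si](c3ccccc3)(c3ccccc3)C(C)(C)C)C[C@H]1CC=C | intermediate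
20 | 2-[(1S,4S,6R,10R,12R)-1-methyl-7-methylidene-6-(prop-2-en-1-yl)-12-(prop-1-en-2-yl)bicyclo[8.2.0]dodecan-4-yl]prop-2-en-1-ol | C=C1CC[C@@H]2C[C@H](C(=C)C)[C@@]2(C)CC[C@H](C(=C)CO)C[C@H]1CC=C | intermediate
21 | 2-[(1S,4S,6R,10R,12R)-1-methyl-7-methylidene-6-(prop-2-en-1-yl)-12-(prop-1-en-2-yl)bicyclo[8.2.0]dodecan-4-yl]prop-2-enal | C=C1CC[C@@H]2C[C@H](C(=C)C)[C@@]2(C)CC[C@H](C(=C)C=O)C[C@H]1CC=C | intermediate (not isolated)
22 | 2-[(1S,4S,6R,10R,12R)-1-methyl-7-methylidene-6-(prop-2-en-1-yl)-12-(prop-1-en-2-yl)bicyclo[8.2.0]dodecan-4-yl]prop-2-enoic acid | C=C1CC[C@@H]2C[C@H](C(=C)C)[C@@]2(C)CC[C@H](C(=C)C(=O)O)C[C@H]1CC=C | intermediate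
23 | methyl 2-[(1S,4S,6R,10R,12R)-1-methyl-7-methylidene-6-(prop-2-en-1-yl)-12-(prop-1-en-2-yl)bicyclo[8.2.0]dodecan-4-yl]prop-2-enoate | C=C1CC[C@@H]2C[C@H](C(=C)C)[C@@]2(C)CC[C@H](C(=C)C(=O)OC)C[C@H]1CC=C | intermediate
24 | methyl 2-[(1S,4S,6R,10R,12R)-1-methyl-7-methylidene-6-(3-methylbut-2-en-1-yl)-12-(prop-1-en-2-yl)bicyclo[8.2.0]dodecan-4-yl]prop-2-enoate | C=C1CC[C@@H]2C[C@H](C(=C)C)[C@@]2(C)CC[C@H](C(=C)C(=O)OC)C[C@H]1CC=C(C)C | target

Total step count: 15. Longest linear sequence: 15 steps from 1.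

Least certain steps

Step 7 (key step). The rearrangement may be slow: the reactive chair needs the C4 side chain axial, and the donor ethoxy group sits on the migrating vinyl unit. Forcing conditions invite fragmentation of the alkoxide. The enol triflate may also be lost by hydrolysis on work-up or by thermal Cope reversal. The fallback sets out from 9 and returns at 19, keeping the carbonyl on C6 and transposing it by addition and reductive allylic substitution instead of cross-coupling. Vinylmagnesium bromide adds to 9 to give the 1,2-divinyl carbinol F1, which has no donor substituent. Its anionic oxy-Cope rearrangement (KH, 18-crown-6) is quenched with dimethyl(methylidene)ammonium iodide to give the Mannich base F2. Quaternisation with MeI and elimination with NaHCO3 give the C7-methylidene C6-ketone F3. 1,2-Addition of allylmagnesium bromide and capture of the alkoxide with methyl chloroformate give the tertiary allylic carbonate F4. The ketene cycloaddition of step 8 then gives the cyclobutanone F5, and the hydrazone reduction of step 9 gives F6. Hydrogenolysis with Pd(OAc)2, PBu3 and HCO2NH4 delivers hydride to the more substituted terminus C6 with inversion, keeps the exocyclic olefin, and gives 19.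

Step 8. Ketene dimerisation may outrun the cycloaddition at 40 °C. Other failure modes are competing attack on the enol ether or side-chain olefin, poor facial selectivity if several ring conformers react, and base-induced epimerisation at C10 or C12 or conjugation of the prop-1-en-2-yl group. The fallback sets out from 13 and returns at 16, building the prop-1-en-2-yl group after the ring. Dichloroketene (Cl3CCOCl, zinc–copper couple, POCl3, Et2O) is far more reactive toward unactivated trisubstituted olefins and has the same regiochemistry; it gives the α,α-dichlorocyclobutanone F7. Zn, NH4Cl, MeOH gives the cyclobutanone F8. The kinetic enolate at the C12 methylene (LDA, −78 °C) adds to acetone to give the aldol F9, which is epimerisable at C12. The hydrazone reduction of step 9 gives the tertiary alcohol F10, and dehydration with the Burgess reagent gives 16.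

Step 10. Oxidative addition and transmetalation at the tetrasubstituted, strained enol triflate may be slow, so protodetriflation can compete. Protonation at C6 may also occur from the wrong face.

Step 9. Condensation at the flanked cyclobutanone may stall, and longer exposure allows epimerisation next to the carbonyl before reduction. The fallback sets out from 14 and returns at 16, using radical deoxygenation. NaBH4 at low temperature gives the cyclobutanol F11. NaH, CS2, MeI give the xanthate F12. Bu3SnH with AIBN (Barton–McCombie deoxygenation) gives 16; the cyclobutyl radical opens too slowly to compete with hydrogen transfer.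

Further compounds

F1 | step 7 | (1R,2S,5S)-1,2-diethenyl-2-methyl-5-{3-[(tert-butyldiphenylsilyl)oxy]prop-1-en-2-yl}cyclohexan-1-ol | O[C@@]1(C=C)C[C@@H](C(=C)CO[Si](c2ccccc2)(c2ccccc2)C(C)(C)C)CC[C@@]1(C)C=C
F2 | step 7 | (5E,9S)-2-[(dimethylamino)methyl]-6-methyl-9-{3-[(tert-butyldiphenylsilyl)oxy]prop-1-en-2-yl}cyclodec-5-en-1-one | CN(C)CC1CC/C=C(C)/CC[C@H](C(=C)CO[Si](c2ccccc2)(c2ccccc2)C(C)(C)C)CC1=O
F3 | step 7 | (5E,9S)-6-methyl-2-methylidene-9-{3-[(tert-butyldiphenylsilyl)oxy]prop-1-en-2-yl}cyclodec-5-en-1-one | C=C1CC/C=C(C)/CC[C@H](C(=C)CO[Si](c2ccccc2)(c2ccccc2)C(C)(C)C)CC1=O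
F4 | step 7 | methyl (5E,9S)-6-methyl-2-methylidene-1-(prop-2-en-1-yl)-9-{3-[(tert-butyldiphenylsilyl)oxy]prop-1-en-2-yl}cyclodec-5-en-1-yl carbonate | C=C1CC/C=C(C)/CC[C@H](C(=C)CO[Si](c2ccccc2)(c2ccccc2)C(C)(C)C)CC1(CC=C)OC(=O)OC
F5 | step 7 | methyl 1-methyl-7-methylidene-11-oxo-6-(prop-2-en-1-yl)-12-(prop-1-en-2-yl)-4-{3-[(tert-butyldiphenylsilyl)oxy]prop-1-en-2-yl}bicyclo[8.2.0]dodecan-6-yl carbonate | C=C1CC[C@@H]2C(=O)[C@H](C(=C)C)[C@@]2(C)CC[C@H](C(=C)CO[Si](c3ccccc3)(c3ccccc3)C(C)(C)C)CC1(CC=C)OC(=O)OC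
F6 | step 7 | methyl 1-methyl-7-methylidene-6-(prop-2-en-1-yl)-12-(prop-1-en-2-yl)-4-{3-[(tert-butyldiphenylsilyl)oxy]prop-1-en-2-yl}bicyclo[8.2.0]dodecan-6-yl carbonate | C=C1CC[C@@H]2C[C@H](C(=C)C)[C@@]2(C)CC[C@H](C(=C)CO[Si](c3ccccc3)(c3ccccc3)C(C)(C)C)CC1(CC=C)OC(=O)OC
F7 | step 8 | (6E)-12,12-dichloro-7-ethoxy-1-methyl-11-oxo-4-{3-[(tert-butyldiphenylsilyl)oxy]prop-1-en-2-yl}bicyclo[8.2.0]dodec-6-en-6-yl trifluoromethanesulfonate | FC(F)(F)S(=O)(=O)O/C1=C(/OCC)CC[C@@H]2C(=O)C(Cl)(Cl)[C@@]2(C)CC[C@H](C(=C)CO[Si](c3ccccc3)(c3ccccc3)C(C)(C)C)C1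
F8 | step 8 | (6E)-7-ethoxy-1-methyl-11-oxo-4-{3-[(tert-butyldiphenylsilyl)oxy]prop-1-en-2-yl}bicyclo[8.2.0]dodec-6-en-6-yl trifluoromethanesulfonate | FC(F)(F)S(=O)(=O)O/C1=C(/OCC)CC[C@@H]2C(=O)C[C@@]2(C)CC[C@H](C(=C)CO[Si](c3ccccc3)(c3ccccc3)C(C)(C)C)C1
F9 | step 8 | (6E)-7-ethoxy-12-(2-hydroxypropan-2-yl)-1-methyl-11-oxo-4-{3-[(tert-butyldiphenylsilyl)oxy]prop-1-en-2-yl}bicyclo[8.2.0]dodec-6-en-6-yl trifluoromethanesulfonate | FC(F)(F)S(=O)(=O)O/C1=C(/OCC)CC[C@@H]2C(=O)[C@H](C(C)(C)O)[C@@]2(C)CC[C@H](C(=C)CO[Si](c3ccccc3)(c3ccccc3)C(C)(C)C)C1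
F10 | step 8 | (6E)-7-ethoxy-12-(2-hydroxypropan-2-yl)-1-methyl-4-{3-[(tert-butyldiphenylsilyl)oxy]prop-1-en-2-yl}bicyclo[8.2.0]dodec-6-en-6-yl trifluoromethanesulfonate | FC(F)(F)S(=O)(=O)O/C1=C(/OCC)CC[C@@H]2C[C@H](C(C)(C)O)[C@@]2(C)CC[C@H](C(=C)CO[Si](c3ccccc3)(c3ccccc3)C(C)(C)C)C1
F11 | step 9 | (6E)-7-ethoxy-11-hydroxy-1-methyl-12-(prop-1-en-2-yl)-4-{3-[(tert-butyldiphenylsilyl)oxy]prop-1-en-2-yl}bicyclo[8.2.0]dodec-6-en-6-yl trifluoromethanesulfonate | FC(F)(F)S(=O)(=O)O/C1=C(/OCC)CC[C@@H]2C(O)[C@H](C(=C)C)[C@@]2(C)CC[C@H](C(=C)CO[Si](c3ccccc3)(c3ccccc3)C(C)(C)C)C1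
F12 | step 9 | O-[C11] S-methyl dithiocarbonate (xanthate) of F11 | FC(F)(F)S(=O)(=O)O/C1=C(/OCC)CC[C@@H]2C(OC(=S)SC)[C@H](C(=C)C)[C@@]2(C)CC[C@H](C(=C)CO[Si](c3ccccc3)(c3ccccc3)C(C)(C)C)C1
A1 | alternative 1 | methyl 2-{(3R,5R)-5-[4-((1R,2S,3R)-2-ethenyl-2-methyl-3-(prop-1-en-2-yl)cyclobutyl)but-1-en-2-yl]-8-methylnona-1,7-dien-3-yl}prop-2-enoate (ring-closing metathesis diene; descriptors indicative, SMILES decisive) | C=C(CC[C@@H]1C[C@H](C(=C)C)[C@@]1(C)C=C)[C@H](CC=C(C)C)C[C@H](C=C)C(=C)C(=O)OC
A2 | alternative 1 | 2,3-didehydro analogue of 24 with a (2E)-C2=C3 ring olefin | C=C1CC[C@@H]2C[C@H](C(=C)C)[C@@]2(C)/C=C/[C@H](C(=C)C(=O)OC)C[C@H]1CC=C(C)C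
A3 | alternative 2 | tricyclic C7-carbinol C3-mesylate with an extra C7–C2 bond (cyclobutane-annulated decalin) | O[C@@]12CC[C@@H]3C[C@H](C(=C)C)[C@@]3(C)[C@@H]1[C@H](OS(C)(=O)=O)[C@H](C(=C)C)C[C@H]2CC=C
A4 | alternative 2 | (2E)-1-methyl-6-(prop-2-en-1-yl)-4,12-di(prop-1-en-2-yl)bicyclo[8.2.0]dodec-2-en-7-one | O=C1CC[C@@H]2C[C@H](C(=C)C)[C@@]2(C)/C=C/[C@H](C(=C)C)C[C@H]1CC=C
A5 | alternative 3 | 1-(cyclobut-1-en-1-yl)-2-ethenyl-2-methyl-3-(prop-2-en-1-yl)-5-(prop-1-en-2-yl)cyclohexan-1-ol | O[C@]1(C2=CCC2)C[C@H](C(=C)C)C[C@@H](CC=C)[C@]1(C)C=C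
A6 | alternative 3 | (7E)-1,7-dimethyl-6-(prop-2-en-1-yl)-4-(prop-1-en-2-yl)bicyclo[8.2.0]dodec-7-en-2-one | O=C1C[C@H](C(=C)C)C[C@@H](CC=C)/C(C)=C/C[C@@H]2CC[C@@]12C
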